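Guaiane numbering is used. The plan cuts C1–C5 and C8–C9 of the hydroazulene. C5, the β-carbon of the ring A enone, and the oxygenated C8 face each other 1,4 across the seven-membered ring, so an ether bridge between them hides both the C8 carbinol and the C4=C5 alkene until a retro-oxa-Michael opening. A furan provides C5–C8 with that oxygen; a tethered chloromethyl ketone provides the C1–C10–C9 oxyallyl cation. Their intramolecular (4+3) cycloaddition forms ring A and the bridged seven-membered ring at once and fixes C1, C5 and C8 from the temporary tether stereocentres C3 and C4. The precursor is a 2,4-disubstituted furan whose C4(methyl)–C3(silyloxy)–C2–C1 tether ends in C(=O)CH2Cl.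

Key step: step 9

Remark: TBS = tert-butyldimethylsilyl, TES = triethylsilyl, Ts = 4-methylbenzenesulfonyl (TBSO, TESO = the silyloxy groups); methyl 5-bromofuran-3-carboxylate is assumed to be a catalogue compound (C5 bromination of methyl furan-3-carboxylate would supply it otherwise).

Step 1
Reactants: 1 methyl 5-bromofuran-3-carboxylate
Product: 2 2-(5-bromofuran-3-yl)propan-2-ol
Conditions: MeMgBr (3 equiv), THF, 0 °C to rt
Reagents that add atoms: methylmagnesium bromide, C[Mg]Br
Why: Double Grignard addition to the ester should give the tertiary carbinol (C11 with C12 and C13), the ring C–Br bond being inert to MeMgBr at this temperature.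

Step 2
Reactants: 2 2-(5-bromofuran-3-yl)propan-2-ol
Product: 3 2-bromo-4-(2-TBSO-propan-2-yl)furan
Conditions: TBSOTf, 2,6-lutidine, CH2Cl2, −78 to 0 °C
Reagents that add atoms: tert-butyldimethylsilyl trifluoromethanesulfonate, CC(C)(C)[Si](C)(C)OS(=O)(=O)C(F)(F)F
Why: Silyl triflate with a hindered pyridine base silylates the tertiary alcohol without free acid, which would ionise the furyl carbinol, and the bulky ether should then survive organolithium, Lewis acid and alkoxide.

Step 3
Reactants: 4 (E)-but-2-en-1-ol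
Product: 6 [(2S,3S)-3-methyloxiran-2-yl]methyl 4-methylbenzenesulfonate, via epoxy alcohol 5 (not isolated)
Conditions: Ti(OiPr)4 (5 mol %), L-(+)-diethyl tartrate (6 mol %), t-BuOOH, 4 Å MS, CH2Cl2, −20 °C; P(OMe)3; then TsCl, Et3N, DMAP (cat.), −10 °C
Reagents that add atoms: tert-butyl hydroperoxide, CC(C)(C)OO; 4-methylbenzenesulfonyl chloride, Cc1ccc(cc1)S(Cl)(=O)=O
Why: Sharpless asymmetric epoxidation with the natural tartrate is reagent-controlled and should give the (2S,3S)-epoxide of the (E)-allylic alcohol, and sulfonylation in the same pot avoids isolating the water-soluble epoxy alcohol and installs the leaving group used in step 4.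

Step 4
Reactants: 3 2-bromo-4-(2-TBSO-propan-2-yl)furan; 6 [(2S,3S)-3-methyloxiran-2-yl]methyl 4-methylbenzenesulfonate
Product: 9 (2R)-2-{(1R)-1-[4-(2-TBSO-propan-2-yl)furan-2-yl]ethyl}oxirane, via furyllithium 7 (not isolated), via hydroxy tosylate 8 (not isolated)
Conditions: n-BuLi, THF, −78 °C; then 6, BF3·OEt2, −78 °C; then K2CO3, MeOH, 0 °C to rt
Reagents that add atoms: none
Why: Bromine–lithium exchange places the metal only at the furan α-carbon remote from the carbinol, the BF3-promoted SN2 epoxide opening should occur with inversion at the methyl-bearing carbon distal to the electron-withdrawing sulfonyloxymethyl group (setting C4 as R while C3 keeps its configuration), and base then closes the C3 alkoxide onto the primary tosylate (3-exo-tet) to the terminal epoxide.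

Step 5
Reactants: 9 (2R)-2-{(1R)-1-[4-(2-TBSO-propan-2-yl)furan-2-yl]ethyl}oxirane
Product: 11 (5S)-5-{(1R)-1-[4-(2-TBSO-propan-2-yl)furan-2-yl]ethyl}oxolan-2-one, via hydroxy acid 10 (not isolated)
Conditions: AcOH, LiN(iPr)2 (2.1 equiv), THF, 0 to 40 °C; then 9, 45 °C; then aq. HCl to pH 3, rt
Reagents that add atoms: acetic acid, CC(O)=O
Why: The acetic acid dianion should open the terminal epoxide by SN2 at the unhindered CH2 (C2), adding C1 and C10 without touching C3, and the γ-hydroxy acid lactonises on mild acidification (known γ-lactone synthesis from epoxides).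

Step 6
Reactants: 11 (5S)-5-{(1R)-1-[4-(2-TBSO-propan-2-yl)furan-2-yl]ethyl}oxolan-2-one
Product: 12 (4S,5R)-4-hydroxy-N-methoxy-N-methyl-5-[4-(2-TBSO-propan-2-yl)furan-2-yl]hexanamide
Conditions: MeNHOMe·HCl, AlMe3, CH2Cl2, 0 °C to rt
Reagents that add atoms: N,O-dimethylhydroxylamine hydrochloride, CNOC.Cl
Why: Weinreb aminolysis of the lactone by the aluminium amide opens the ring to the N-methoxy-N-methylamide at C10 and frees the C3 hydroxyl, no stereocentre being involved.

Step 7
Reactants: 12 (4S,5R)-4-hydroxy-N-methoxy-N-methyl-5-[4-(2-TBSO-propan-2-yl)furan-2-yl]hexanamide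
Product: 13 (4S,5R)-N-methoxy-N-methyl-5-[4-(2-TBSO-propan-2-yl)furan-2-yl]-4-TESO-hexanamide
Conditions: TESCl, imidazole, DMF, 0 °C to rt
Reagents that add atoms: chlorotriethylsilane, CC[Si](Cl)(CC)CC
Why: Standard silylation masks the C3 carbinol, the latent C3 ketone, so that it can neither form a hemiketal with C10 nor interfere with enolisation in the key step.

Step 8
Reactants: 13 (4S,5R)-N-methoxy-N-methyl-5-[4-(2-TBSO-propan-2-yl)furan-2-yl]-4-TESO-hexanamide
Product: 14 (5S,6R)-1-chloro-6-[4-(2-TBSO-propan-2-yl)furan-2-yl]-5-TESO-heptan-2-one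
Conditions: ICH2Cl, MeLi·LiBr, THF, −78 °C; then AcOH
Reagents that add atoms: chloroiodomethane, ClCI
Why: Chloromethyllithium formed by iodine–lithium exchange adds once to the Weinreb amide because the chelated tetrahedral adduct persists until the acidic quench, which gives the chloromethyl ketone (C9) without any electrophilic chlorination in the presence of the furan.

Step 9
Reactants: 14 (5S,6R)-1-chloro-6-[4-(2-TBSO-propan-2-yl)furan-2-yl]-5-TESO-heptan-2-one
Product: 16 (1S,3S,4R,5S,8R)-5,8-epoxy-11-TBSO-3-TESO-14-norguai-6-en-10-one, via oxyallyl zwitterion 15 (not isolated)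
Conditions: NaOCH2CF3 (1.5 equiv), CF3CH2OH, 0.01 M, 0 °C to rt
Reagents that add atoms: none
Why: Trifluoroethoxide enolises the ketone toward C1 and the enolate expels chloride from C9 to give the oxyallyl cation C1–C10–C9 (zwitterion 15), which the tethered electron-rich 2,4-dialkylfuran should trap across C5 and C8 in a concerted or rapid stepwise (4+3) event; the closest known reaction type is the base-induced intramolecular (4+3) cycloaddition of α-chloro ketone-derived oxyallyl cations with tethered furans in fluorinated alcohols. Ring A closes by 5-exo-trig attack of C1 on furan carbon C5 through the three-atom tether C2–C3–C4, and the seven-membered ring closes when C9 bonds to C8 on the same furan face (7-exo-trig capture of the furan-derived oxocarbenium ion by the enolate), the furan oxygen remaining as the C5–O–C8 bridge. C5 and C8 are fixed together by the furan face that is attacked, and C4 selects it: in the forming five-membered ring the C4 methyl and the trans C3 silyloxy group can both be pseudo-equatorial, the methyl anti to the incoming C1, only on the face that gives (5S,8R). C1 is set by the compact mode of addition that furans prefer under these ionic conditions (oxyallyl oxygen over C6=C7, tether on the enolate carbon syn to that oxygen), which leaves C1–H on the side of the oxygen bridge and the C1–C2 bond equatorial on the new pyranone chair. The step needs cycloaddition to outrun substitution at C9 and Favorskii collapse, one furan face, and the compact mode; high dilution in the weakly nucleophilic solvent, the donor-substituted furan and the two tether stereocentres provide for these, and C1, being α to the C10 carbonyl, stays open to base equilibration, which should favour the equatorial isomer.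

Step 10
Reactants: 16 (1S,3S,4R,5S,8R)-5,8-epoxy-11-TBSO-3-TESO-14-norguai-6-en-10-one
Product: 17 (1R,3S,4R,5R,8R)-5,8-epoxy-11-TBSO-3-TESO-guaia-6,10(14)-diene
Conditions: Ph3PCH3Br, KOtBu, THF, 0 °C to rt
Reagents that add atoms: methyltriphenylphosphonium bromide, [Br-].C[P+](c1ccccc1)(c1ccccc1)c1ccccc1
Why: Wittig methylenation of the accessible bicyclic ketone adds C14 and removes the C10 carbonyl before the enone is unmasked, so that C1 is no longer α to a ketone, and the bridgehead C–O bonds lie near the enolate plane and should not eliminate.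

Step 11
Reactants: 17 (1R,3S,4R,5R,8R)-5,8-epoxy-11-TBSO-3-TESO-guaia-6,10(14)-diene
Product: 18 (1R,3S,4R,5R,8R)-5,8-epoxyguaia-6,10(14)-diene-3,11-diol
Conditions: Bu4NF (4 equiv), THF, 50 °C
Reagents that add atoms: none
Why: Fluoride cleaves both silyl ethers of a substrate that carries no base-sensitive group, freeing the C3 carbinol for oxidation and the C11 carbinol for the last acylation.

Step 12
Reactants: 18 (1R,3S,4R,5R,8R)-5,8-epoxyguaia-6,10(14)-diene-3,11-diol
Product: 20 (1R,8R)-8,11-dihydroxyguaia-4,6,10(14)-trien-3-one, via bridged ketone 19 (not isolated)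
Conditions: NPr4RuO4 (5 mol %), N-methylmorpholine N-oxide, 4 Å MS, CH2Cl2, rt; then DBU (0.2 equiv), 0 °C
Reagents that add atoms: none
Why: Ley–Griffith oxidation converts only the secondary C3 alcohol into the ketone, and amine base then enolises toward C4 and expels the C5–O bond (E1cB, retro-oxa-Michael), which should open the bridge to the C4=C5 enone and release C8–OH with the configuration fixed in step 9.

Step 13
Reactants: 20 (1R,8R)-8,11-dihydroxyguaia-4,6,10(14)-trien-3-one
Product: 21 (1R,8R)-11-hydroxy-3-oxoguaia-4,6,10(14)-trien-8-yl propanoate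
Conditions: (EtCO)2O (1.2 equiv), Et3N, DMAP (cat.), CH2Cl2, 0 °C
Reagents that add atoms: propanoic anhydride, CCC(=O)OC(=O)CC
Why: DMAP-catalysed acylation should esterify the secondary allylic C8 alcohol selectively, the tertiary C11 alcohol reacting far more slowly.

Step 14
Reactants: 21 (1R,8R)-11-hydroxy-3-oxoguaia-4,6,10(14)-trien-8-yl propanoate
Product: 22 (1R,7S,8R,10S)-11-hydroxy-3-oxoguai-4-en-8-yl propanoate
Conditions: H2 (1 atm), Rh/Al2O3 (5 wt %), EtOAc, rt
Reagents that add atoms: none
Why: Heterogeneous hydrogenation should saturate the exocyclic C10 alkene and the C6=C7 γ,δ-alkene of the dienone but not the tetrasubstituted C4=C5 enone, and hydrogen should reach the α face of both because C1 (H β) holds C9 and C10 below the planar dienone while the C8 propanoate stands pseudo-axial on the β face, which sets C7 (S) and C10 (S) with their carbon substituents cis to the ester.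

Step 15
Reactants: 22 (1R,7S,8R,10S)-11-hydroxy-3-oxoguai-4-en-8-yl propanoate
Product: 23 (1R,7S,8R,10S)-11-acetoxy-3-oxoguai-4-en-8-yl propanoate
Conditions: Ac2O (10 equiv), Et3N, DMAP (1 equiv), CH2Cl2, 40 °C
Reagents that add atoms: acetic anhydride, CC(=O)OC(C)=O
Why: Nucleophilic catalysis by DMAP with excess anhydride acetylates the hindered tertiary alcohol under basic, non-ionising conditions, which should keep the C8 propanoate in place.

Compound list
1 | methyl 5-bromofuran-3-carboxylate | COC(=O)c1coc(Br)c1 | starting material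
2 | 2-(5-bromofuran-3-yl)propan-2-ol | CC(C)(O)c1coc(Br)c1 | intermediate
3 | 2-bromo-4-(2-TBSO-propan-2-yl)furan | CC(C)(O[Si](C)(C)C(C)(C)C)c1coc(Br)c1 | intermediate
4 | (E)-but-2-en-1-ol | C/C=C/CO | starting material
5 | [(2S,3S)-3-methyloxiran-2-yl]methanol | OC[C@@H]1O[C@H]1C | intermediate
6 | [(2S,3S)-3-methyloxiran-2-yl]methyl 4-methylbenzenesulfonate | Cc1ccc(cc1)S(=O)(=O)OC[C@@H]1O[C@H]1C | intermediate
7 | [4-(2-TBSO-propan-2-yl)furan-2-yl]lithium | [Li]c1cc(C(C)(C)O[Si](C)(C)C(C)(C)C)co1 | intermediate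
8 | (2R,3R)-2-hydroxy-3-[4-(2-TBSO-propan-2-yl)furan-2-yl]butyl 4-methylbenzenesulfonate | Cc1ccc(cc1)S(=O)(=O)OC[C@H](O)[C@@H](C)c1cc(C(C)(C)O[Si](C)(C)C(C)(C)C)co1 | intermediate
9 | (2R)-2-{(1R)-1-[4-(2-TBSO-propan-2-yl)furan-2-yl]ethyl}oxirane | C1O[C@@H]1[C@@H](C)c1cc(C(C)(C)O[Si](C)(C)C(C)(C)C)co1 | intermediate
10 | (4S,5R)-4-hydroxy-5-[4-(2-TBSO-propan-2-yl)furan-2-yl]hexanoic acid | OC(=O)CC[C@H](O)[C@@H](C)c1cc(C(C)(C)O[Si](C)(C)C(C)(C)C)co1 | intermediate
11 | (5S)-5-{(1R)-1-[4-(2-TBSO-propan-2-yl)furan-2-yl]ethyl}oxolan-2-one | O=C1CC[C@H](O1)[C@@H](C)c1cc(C(C)(C)O[Si](C)(C)C(C)(C)C)co1 | intermediate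
12 | (4S,5R)-4-hydroxy-N-methoxy-N-methyl-5-[4-(2-TBSO-propan-2-yl)furan-2-yl]hexanamide | CON(C)C(=O)CC[C@H](O)[C@@H](C)c1cc(C(C)(C)O[Si](C)(C)C(C)(C)C)co1 | intermediate
13 | (4S,5R)-N-methoxy-N-methyl-5-[4-(2-TBSO-propan-2-yl)furan-2-yl]-4-TESO-hexanamide | CON(C)C(=O)CC[C@H](O[Si](CC)(CC)CC)[C@@H](C)c1cc(C(C)(C)O[Si](C)(C)C(C)(C)C)co1 | intermediate
14 | (5S,6R)-1-chloro-6-[4-(2-TBSO-propan-2-yl)furan-2-yl]-5-TESO-heptan-2-one (key-step precursor) | ClCC(=O)CC[C@H](O[Si](CC)(CC)CC)[C@@H](C)c1cc(C(C)(C)O[Si](C)(C)C(C)(C)C)co1 | intermediate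
15 | oxyallyl zwitterion of 14 (C9 cation, C10 enolate oxygen, C1=C10) | [CH2+]C([O-])=CC[C@H](O[Si](CC)(CC)CC)[C@@H](C)c1cc(C(C)(C)O[Si](C)(C)C(C)(C)C)co1 | intermediate
16 | (1S,3S,4R,5S,8R)-5,8-epoxy-11-TBSO-3-TESO-14-norguai-6-en-10-one (key-step product) | O1[C@@H]2CC(=O)[C@H]3C[C@H](O[Si](CC)(CC)CC)[C@@H](C)[C@]13C=C2C(C)(C)O[Si](C)(C)C(C)(C)C | intermediate
17 | (1R,3S,4R,5R,8R)-5,8-epoxy-11-TBSO-3-TESO-guaia-6,10(14)-diene | O1[C@@H]2CC(=C)[C@H]3C[C@H](O[Si](CC)(CC)CC)[C@@H](C)[C@]13C=C2C(C)(C)O[Si](C)(C)C(C)(C)C | intermediate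
18 | (1R,3S,4R,5R,8R)-5,8-epoxyguaia-6,10(14)-diene-3,11-diol | O1[C@@H]2CC(=C)[C@H]3C[C@H](O)[C@@H](C)[C@]13C=C2C(C)(C)O | intermediate
19 | (1R,4S,5R,8R)-5,8-epoxy-11-hydroxyguaia-6,10(14)-dien-3-one | O1[C@@H]2CC(=C)[C@H]3CC(=O)[C@@H](C)[C@]13C=C2C(C)(C)O | intermediate
20 | (1R,8R)-8,11-dihydroxyguaia-4,6,10(14)-trien-3-one | O[C@@H]1CC(=C)[C@H]2CC(=O)C(C)=C2C=C1C(C)(C)O | intermediate
21 | (1R,8R)-11-hydroxy-3-oxoguaia-4,6,10(14)-trien-8-yl propanoate | CCC(=O)O[C@@H]1CC(=C)[C@H]2CC(=O)C(C)=C2C=C1C(C)(C)O | intermediate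
22 | (1R,7S,8R,10S)-11-hydroxy-3-oxoguai-4-en-8-yl propanoate | CCC(=O)O[C@@H]1C[C@H](C)[C@H]2CC(=O)C(C)=C2C[C@@H]1C(C)(C)O | intermediate
23 | (1R,7S,8R,10S)-11-acetoxy-3-oxoguai-4-en-8-yl propanoate (CNP0288556.1) | CCC(=O)O[C@@H]1C[C@H](C)[C@H]2CC(=O)C(C)=C2C[C@@H]1C(C)(C)OC(C)=O | target

Total step count: 15. Longest linear sequence: 14 steps (steps 1, 2 and 4–15, from 1 to 23).

Steps most likely to fail

Step 9. Displacement of the primary chloride by trifluoroethoxide or Favorskii collapse may outrun cycloaddition, and the short tether may erode the compact-mode preference so that C1 forms in the wrong sense. The fallback generates a halogen-stabilised cation and removes the halogen afterwards, as is known for polychloro ketone–furan cycloadditions. It sets out from 13: LiCHCl2 (from CH2Cl2 and LiN(iPr)2, THF, −95 °C) would give the dichloromethyl ketone F1; NaOCH2CF3 in CF3CH2OH would ionise it through the chlorine-stabilised oxyallyl zwitterion F2 to the 9-chloro cycloadduct F3; Zn(Cu), NH4Cl, MeOH would remove the chlorine through the C9 zinc enolate, and brief K2CO3 in MeOH would, if needed, equilibrate C1 through the C10 enolate. The fallback comes back to the route at 16.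

Step 14. Face selection at C10 may be poor because the exocyclic alkene is only homoallylic to C8, and allylic C–O hydrogenolysis may compete. The fallback sets C10 from an endocyclic alkene that is allylic to C8. It sets out from 16: KN(SiMe3)2 and PhNTf2 at −78 °C would give the less substituted C9=C10 enol triflate F4; Me2CuLi would replace triflate by methyl to give the 10-methyl diene F5; Bu4NF would give the diol F6; NPr4RuO4 with N-methylmorpholine N-oxide and then Et3N would give, through the bridged ketone F7, the dienone diol F8; propanoic anhydride with DMAP would give the propanoate F9, in which C6=C7 and C9=C10 both flank the pseudo-axial C8 ester. Hydrogenation over Rh/Al2O3 would then bring the fallback back to the route at 22.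

Step 4. The furyllithium may attack the sulfonate instead of the BF3-activated epoxide, or the Lewis acid may ionise the tertiary silyl ether. The fallback opens an ether-protected epoxide and builds the terminal epoxide afterwards. It sets out from 5 (made from 4 as in step 3): t-BuPh2SiCl, Et3N and DMAP in the epoxidation pot would give the silyl ether F10; 7 and BF3·OEt2 at −78 °C would open it at the methyl-bearing carbon to the hydroxy silyl ether F11; Bu4NF at 0 °C would cleave the primary silyl ether to the diol F12; TsCl, Et3N and catalytic Bu2SnO would sulfonylate the primary hydroxyl. The fallback comes back to the route at 8, which closes to 9 as in step 4.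

Further compounds
F1 | step 9 | (5S,6R)-1,1-dichloro-6-[4-(2-TBSO-propan-2-yl)furan-2-yl]-5-TESO-heptan-2-one | ClC(Cl)C(=O)CC[C@H](O[Si](CC)(CC)CC)[C@@H](C)c1cc(C(C)(C)O[Si](C)(C)C(C)(C)C)co1
F2 | step 9 | 9-chloro oxyallyl zwitterion of F1 | Cl[CH+]C([O-])=CC[C@H](O[Si](CC)(CC)CC)[C@@H](C)c1cc(C(C)(C)O[Si](C)(C)C(C)(C)C)co1
F3 | step 9 | 9-chloro derivative of 16 (either C9 epimer) | O1[C@@H]2C(Cl)C(=O)[C@H]3C[C@H](O[Si](CC)(CC)CC)[C@@H](C)[C@]13C=C2C(C)(C)O[Si](C)(C)C(C)(C)C
F4 | step 14 | 5,8-epoxy-11-TBSO-3-TESO-14-norguaia-6,9-dien-10-yl trifluoromethanesulfonate | O1[C@@H]2C=C(OS(=O)(=O)C(F)(F)F)[C@H]3C[C@H](O[Si](CC)(CC)CC)[C@@H](C)[C@]13C=C2C(C)(C)O[Si](C)(C)C(C)(C)C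
F5 | step 14 | 5,8-epoxy-11-TBSO-3-TESO-guaia-6,9-diene | O1[C@@H]2C=C(C)[C@H]3C[C@H](O[Si](CC)(CC)CC)[C@@H](C)[C@]13C=C2C(C)(C)O[Si](C)(C)C(C)(C)C
F6 | step 14 | 5,8-epoxyguaia-6,9-diene-3,11-diol | O1[C@@H]2C=C(C)[C@H]3C[C@H](O)[C@@H](C)[C@]13C=C2C(C)(C)O
F7 | step 14 | 5,8-epoxy-11-hydroxyguaia-6,9-dien-3-one | O1[C@@H]2C=C(C)[C@H]3CC(=O)[C@@H](C)[C@]13C=C2C(C)(C)O
F8 | step 14 | (1R,8R)-8,11-dihydroxyguaia-4,6,9-trien-3-one | O[C@@H]1C=C(C)[C@H]2CC(=O)C(C)=C2C=C1C(C)(C)O
F9 | step 14 | (1R,8R)-11-hydroxy-3-oxoguaia-4,6,9-trien-8-yl propanoate | CCC(=O)O[C@@H]1C=C(C)[C@H]2CC(=O)C(C)=C2C=C1C(C)(C)O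
F10 | step 4 | tert-butyl{[(2S,3S)-3-methyloxiran-2-yl]methoxy}diphenylsilane | CC(C)(C)[Si](OC[C@@H]1O[C@H]1C)(c1ccccc1)c1ccccc1
F11 | step 4 | (2R,3R)-1-[tert-butyl(diphenyl)silyl]oxy-3-[4-(2-TBSO-propan-2-yl)furan-2-yl]butan-2-ol | CC(C)(C)[Si](OC[C@H](O)[C@@H](C)c1cc(C(C)(C)O[Si](C)(C)C(C)(C)C)co1)(c1ccccc1)c1ccccc1
F12 | step 4 | (2R,3R)-3-[4-(2-TBSO-propan-2-yl)furan-2-yl]butane-1,2-diol | OC[C@H](O)[C@@H](C)c1cc(C(C)(C)O[Si](C)(C)C(C)(C)C)co1
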